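**Early hours.** In the early hours of the alder run, open intermediate reaches 68.6% by 3.00 h while target reads 1.0%. Reagent turns substrate into open intermediate, and open intermediate can take a further substrate into side product.

all flasks: reagent 0.375 M
- alder: substrate 0.15 M; partner 0.27 M; run made earlier
- birch: substrate 0.21 M; partner 0.27 M; run made earlier
- elm: substrate 0.33 M; partner 0.27 M; run made earlier
- summer: substrate 0.15 M; partner 0.270 M; everything together in a closed stirred flask, run for 15 h; time 15 h
- winter: substrate 0.15 M; partner 0.270 M; one stirred flow tank at steady state, fed with the mixture as stated, mean residence time 15 h
- autumn: substrate 0.15 M (fed, over 7.50 h); partner 0.270 M; all but substrate at the start; substrate goes in evenly over 7.50 h, the run ends at 15 h; time 15 h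
- dusk: substrate 0.15 M; partner 0.270 M (fed, over 7.50 h); a stirred flask in which partner is dosed at a steady rate over 7.50 h without added volume, worked up at 15 h; time 15 h

| run | time / h | open intermediate / % | target / % |
|---|---|---|---|
| alder | 1.33 | 60.1 | 0.6 |
| alder | 3.00 | 68.6 | 1.0 |
| alder | 6.00 | 66.1 | 4.9 |
| alder | 15.0 | 53.6 | 18.5 |
| birch | 1.33 | 54.4 | 0 |
| birch | 3.00 | 59.7 | 1.0 |
| birch | 6.00 | 57.8 | 3.9 |
| birch | 15.0 | 48.5 | 13.9 |
| elm | 2.00 | 44.3 | 0.5 |
| elm | 5.00 | 43.9 | 1.7 |
| elm | 10.0 | 40.5 | 3.9 |
| elm | 15.0 | 38.1 | 7.0 |

(each reading ± 0.3 percentage points)

- percentages count the substrate that a species holds: one idle adduct or side product counts as two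
- target is meant together with its idle adduct
- the stated concentrations are those of everything mixed, before any reaction; amounts are the same in each set-up
- steps under discussion: open intermediate + second intermediate -> target; reagent + partner -> second intermediate; 2 second intermediate -> homo product; substrate + open intermediate -> side product; substrate + reagent -> open intermediate; substrate + target <-> idle adduct
- the feed brings no volume worth counting
- the earlier runs were made in a closed, stirred flask
- in an amount of target, one idle adduct counts as one target

1. the set-up with the highest amount of open intermediate at the outlet or at the end, in percent of the substrate put in ("none" if the first two lie within 2 percentage points) (summer / winter / autumn / dusk / none)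
2. amount of open intermediate at the outlet or at the end, in percent of the substrate put in, summer
3. amount of open intermediate at the outlet or at the end, in percent of the substrate put in, winter
4. amount of open intermediate at the outlet or at the end, in percent of the substrate put in, autumn
5. amount of open intermediate at the outlet or at the end, in percent of the substrate put in, dusk

**First round.** Setting the idle adduct aside, substrate meets either reagent or open intermediate, so the share lost should follow the ratio of substrate charge to reagent charge. The loss is read at the end of a run as what open intermediate and target leave uncounted: 27.9% in alder at ratio 0.400, and 54.9% in elm at ratio 0.880. Loss over ratio gives 0.698 from alder and 0.624 from elm, so the two ways part.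

**Second round.** The first round counts every turned substrate as open intermediate, and that cheats more in elm than in alder, since the loss in elm is larger. The first answer therefore goes back in: the ratio is multiplied by one minus a third of the loss, a weight chosen from the alder and elm readings. Alder now gives 0.769 and elm 0.764, which agree, but the weight was chosen for that. Birch took no part in the choice: its loss of 37.6% at ratio 0.560 gives 0.768, in line with alder. This figure, the end loss per unit of ratio after the correction, is the loss factor, a selectivity factor.

**Own reckoning.** Partner stands in neither of these steps and dusk has the ratio of alder, so this reckoning keeps the dusk loss at 27.9%. That leaves 72.1% to share between open intermediate and target.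

**The forecast.** It gives 53.6% for summer, 42% for winter, 56% for autumn and 59% for dusk, and it chooses dusk: “Dosing partner delays second intermediate, so less target forms”. Within the reckoned share, its dusk figure leaves 13 percentage points for target.

**The result.** The flasks give 53.4% in summer, 40.6% in winter, 51.5% in autumn and 59.8% in dusk, which stands highest, so the choice is dusk.

    open intermediate + second intermediate → target (k = 1.50 × 10⁻⁴ L mol⁻¹ s⁻¹)
    reagent + partner → second intermediate (k = 3.80 × 10⁻⁵ L mol⁻¹ s⁻¹)
    2 second intermediate → homo product (k = 8.10 × 10⁻⁵ L mol⁻¹ s⁻¹)
    substrate + open intermediate → side product (k = 7.20 × 10⁻⁴ L mol⁻¹ s⁻¹)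
    substrate + reagent → open intermediate (k = 9.20 × 10⁻⁴ L mol⁻¹ s⁻¹)
    substrate + target ⇌ idle adduct, settled at all times (K = 19.0 L mol⁻¹)

**Neighbouring flask.** At the end, dusk holds side product 27.5% and target 12.7%, against the reckoned loss of 27.9%. The neighbouring flask is dusk with substrate cut to 0.037 M, which makes the ratio 0.0987. The loss factor gives 7.59% on the first round and 7.40% on the second. That flask ends with open intermediate 69.5%, target 23.0% and side product 7.48%.

The readings stem from a simulated flask with constants of no real substance, noise included.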